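## Retrosynthetic overview

- **Feature:** in ring A, C8a lies between C8(OMe) and C4a, so the C4a≡C8a aryne is a 3-methoxyaryne. Its built-in polarisation (C4a electrophilic) matches a 2-amino diene that carries the whole chain C4–C3–C2–C1.
- **Disconnections:** C3–CHO goes back to a C3 ketone (enol triflate toward benzylic C4, then carbonylative formylation). Ring B goes back to a [4+2] addition that forms C4–C4a and C1–C8a.
- **Stereocontrol:** C1 is set in the cycloaddition by a 2-(methoxymethyl)pyrrolidine group on C3. C2 is set afterwards by strain-controlled enamine equilibration.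
- **Ring order:** ring A and the pendant guaiacyl ring are bought as benzyl ethers. Ring B is the only ring made (step 7).
- **Fragments:** the silylaryl triflate comes from directed ortho-metalation (3 steps). The diene comes from a Morita–Baylis–Hillman reaction, allylic transposition with BnOH and enamine condensation (3 steps). All three benzyl groups fall together in the last step.

Key step: step 7

Numbering remark: all bicyclic compounds carry the numbering of the target (C1 = ArCH, C2 = CH–CH2O, C3, C4, C4a, C5–C8, C8a). The SMILES strings are decisive for configuration.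

The two enantiomers of 2-(methoxymethyl)pyrrolidine are equally commercial. The one that gives the (1R) product in step 7 is meant.

## Route

Step 1
Reactants: 1 4-(benzyloxy)-3-methoxyphenol
Product: 2 4-(benzyloxy)-3-methoxyphenyl N-isopropylcarbamate
Conditions: i-PrNCO, Et3N (cat.), CH2Cl2, rt
Reagents that add atoms: isopropyl isocyanate, CC(C)N=C=O
Why: Base-catalysed addition of the phenol to the isocyanate (carbamoylation) installs the strongest oxygen-based directing group in a form that can later be removed under mild conditions.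

Step 2
Reactants: 2 4-(benzyloxy)-3-methoxyphenyl N-isopropylcarbamate
Product: 6 4-(benzyloxy)-3-methoxy-2-(trimethylsilyl)phenyl N-isopropylcarbamate, via N-silyl carbamate 3 (not isolated), via C2 aryllithium 4 (not isolated), via bis-silyl carbamate 5 (not isolated)
Conditions: TMEDA, TBSOTf, Et2O, 0 °C → rt; TMEDA, n-BuLi (2 equiv), −78 °C; Me3SiCl, −78 °C → rt; aq NaHSO4
Reagents that add atoms: chlorotrimethylsilane, C[Si](C)(C)Cl; tert-butyldimethylsilyl trifluoromethanesulfonate, CC(C)(C)[Si](C)(C)OS(=O)(=O)C(F)(F)F (silyl group present only in 3–5); n-butyllithium, [Li]CCCC (lithium present only in 4)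
Why: Directed ortho-metalation: once in-situ N-silylation has masked the N–H, n-BuLi·TMEDA is guided by the carbamate and the methoxy group to their common ortho position C2, which at −78 °C in Et2O should outrun lithiation at C6 or at the benzylic OCH2Ph, and Me3SiCl traps the anion while the N–Si bond falls off on acidic work-up.

Step 3
Reactants: 6 4-(benzyloxy)-3-methoxy-2-(trimethylsilyl)phenyl N-isopropylcarbamate
Product: 8 4-(benzyloxy)-3-methoxy-2-(trimethylsilyl)phenyl trifluoromethanesulfonate, via 2-silylphenol 7 (not isolated)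
Conditions: DBU, Et2NH, MeCN, 40 °C; then PhNTf2, rt
Reagents that add atoms: N-phenylbis(trifluoromethanesulfonimide), O=S(=O)(N(c1ccccc1)S(=O)(=O)C(F)(F)F)C(F)(F)F
Why: DBU triggers E1cB loss of isopropyl isocyanate from the secondary carbamate (Et2NH scavenges it as a urea), and the freed phenolate is O-sulfonylated in the same pot under conditions too mild for protodesilylation.

Step 4
Reactants: 9 4-(benzyloxy)-3-methoxybenzaldehyde (O-benzylvanillin); 10 methyl vinyl ketone
Product: 11 rac-3-{[4-(benzyloxy)-3-methoxyphenyl](hydroxy)methyl}but-3-en-2-one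
Conditions: DABCO (0.5 equiv), 1,4-dioxane/H2O (1:1), rt
Reagents that add atoms: none
Why: Morita–Baylis–Hillman reaction: DABCO adds to 10 and the zwitterionic enolate attacks the aldehyde, the aqueous medium speeding up the slow addition to this electron-rich aldehyde, and the racemic carbinol centre is erased in step 5.

Step 5
Reactants: 11 rac-3-{[4-(benzyloxy)-3-methoxyphenyl](hydroxy)methyl}but-3-en-2-one
Product: 12 (E)-3-[(benzyloxy)methyl]-4-[4-(benzyloxy)-3-methoxyphenyl]but-3-en-2-one
Conditions: BnOH (5 equiv), TsOH·H2O (10 mol %), CH2Cl2, 40 °C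
Reagents that add atoms: benzyl alcohol, OCc1ccccc1
Why: Acid-catalysed allylic transposition (SN1′-type etherification known for Morita–Baylis–Hillman alcohols): the p-alkoxybenzylic allyl cation forms easily and its reversible capture by BnOH drains to the conjugated primary ether, with the aryl group trans to the acetyl group (E) to avoid A(1,3) strain.

Step 6
Reactants: 12 (E)-3-[(benzyloxy)methyl]-4-[4-(benzyloxy)-3-methoxyphenyl]but-3-en-2-one; 13 2-(methoxymethyl)pyrrolidine (enantiomer chosen for the (1R) cycloadduct 16)
Product: 14 1-{(3Z)-3-[(benzyloxy)methyl]-4-[4-(benzyloxy)-3-methoxyphenyl]buta-1,3-dien-2-yl}-2-(methoxymethyl)pyrrolidine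
Conditions: TiCl4 (0.6 equiv), Et3N (4 equiv), toluene, 0 °C → rt; filtration under argon, used crude
Reagents that add atoms: none
Why: TiCl4-mediated enamine condensation: the iminium ion has acidic hydrogens only on its methyl group, so it can give only the cross-conjugated 2-amino diene, with the alkene geometry kept (aryl trans to the amino-vinyl unit, descriptor now Z only because CH2OBn outranks the nitrogen-bearing carbon).

Step 7
Reactants: 8 4-(benzyloxy)-3-methoxy-2-(trimethylsilyl)phenyl trifluoromethanesulfonate; 14 the 2-amino diene of step 6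
Product: 16 1-{(1R)-7-(benzyloxy)-1-[4-(benzyloxy)-3-methoxyphenyl]-2-[(benzyloxy)methyl]-8-methoxy-1,4-dihydronaphthalen-3-yl}-2-(methoxymethyl)pyrrolidine (C2=C3 enamine), via 4-(benzyloxy)-3-methoxybenzyne 15 (not isolated)
Conditions: CsF (3 equiv), MeCN/toluene (1:3), 4 Å MS, argon, 0 °C → rt; used crude
Reagents that add atoms: none
Why: Proposed new method: fluoride attack on silicon and loss of triflate from 8 release aryne 15, in which the inductively withdrawing C8 methoxy group distorts the triple bond so that C4a (meta to OMe) is the electrophilic end, and the enamine β-carbon C4 of 14 bonds there ahead of C1–C8a bonding in a concerted but strongly asynchronous, suprafacial [4+2] cycloaddition. Ring B is closed as a six-membered carbocycle by an untethered intermolecular cycloaddition, and even at the stepwise limit the aryl anion at C8a should close on C1 of the unsaturated iminium ion (6-endo conjugate mode) more readily than on C3 (strained benzocyclobutene, the [2+2] outcome). The closest known reaction types are regioselective Diels–Alder reactions of 3-alkoxyarynes with 2-oxygenated dienes, auxiliary-controlled aryne cycloadditions of acyclic dienes, and the face-selective cycloadditions of 2-(methoxymethyl)pyrrolidine-derived 2-amino dienes with nitroalkenes; their combination is what is new. C1, the only new stereocentre, is controlled by the auxiliary: A(1,3) strain against the C2 CH2OBn group turns the pyrrolidine stereocentre toward the =CH2 terminus with its CH2OMe arm standing over one diene face, so the flat aryne (no endo/exo issue) takes the open face, which for the appropriate enantiomer of the amine and the aryl-outside alkene geometry places C1–H as in the target (descriptor 1R in 16 only because C2 outranks the aryl group). The step needs regioselectivity (secured by the matched polarisation of aryne and enamine), periselectivity for [4+2] over [2+2] (helped by the s-cis bias of the 2,3-disubstituted diene) and facial selectivity, which rests on the auxiliary alone and is the unproven part.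

Step 8
Reactants: 16 the C2=C3 enamine of step 7
Product: 18 (1S,2S)-7-(benzyloxy)-1-[4-(benzyloxy)-3-methoxyphenyl]-2-[(benzyloxy)methyl]-8-methoxy-1,4-dihydronaphthalen-3(2H)-one (1,2-trans 2-tetralone), via conjugated enamine 17 (not isolated)
Conditions: AcOH (1 equiv), THF, argon, rt; then AcOH/NaOAc buffer (pH 5), H2O, 0 °C → rt
Reagents that add atoms: water, O
Why: Enamine isomerisation and hydrolysis under thermodynamic control: reversible C2-protonation and C4-deprotonation move the double bond into conjugation with ring A, and in 17 A(1,3) strain with the pyrrolidine forces the C2 CH2OBn group axial while peri strain with the C8 OMe keeps the C1 aryl axial, so C2 should settle trans to C1 before water cleaves the C3–N bond through protonation at C4, which does not touch C2.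

Step 9
Reactants: 18 the trans 2-tetralone of step 8
Product: 20 (1S,2S)-7-(benzyloxy)-1-[4-(benzyloxy)-3-methoxyphenyl]-2-[(benzyloxy)methyl]-8-methoxy-1,2-dihydronaphthalen-3-yl trifluoromethanesulfonate, via potassium enolate 19 (not isolated)
Conditions: KN(SiMe3)2, THF, −78 °C; N-(5-chloropyridin-2-yl)bis(trifluoromethanesulfonimide), −78 → −40 °C; aq NH4Cl
Reagents that add atoms: N-(5-chloropyridin-2-yl)bis(trifluoromethanesulfonimide), O=S(=O)(N(c1ccc(Cl)cn1)S(=O)(=O)C(F)(F)F)C(F)(F)F; potassium bis(trimethylsilyl)amide, C[Si](C)(C)[N-][Si](C)(C)C.[K+] (potassium present only in 19)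
Why: Regioselective enol triflate formation: the benzylic C4 hydrogens are by far the more acidic and the less hindered, so only the ring-A-conjugated enolate should form, which leaves C2–H and the β-benzyloxy group untouched (no epimerisation, no E1cB) and is O-triflated at low temperature.

Step 10
Reactants: 20 the enol triflate of step 9
Product: 21 (1S,2R)-7-(benzyloxy)-1-[4-(benzyloxy)-3-methoxyphenyl]-2-[(benzyloxy)methyl]-8-methoxy-1,2-dihydronaphthalene-3-carbaldehyde
Conditions: Pd(OAc)2 (5 mol %), dppp, CO (1 atm), Et3SiH, Et3N, DMF, 60 °C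
Reagents that add atoms: carbon monoxide, [C-]#[O+]
Why: Palladium-catalysed reductive carbonylation (formylation) of a vinyl triflate: zerovalent palladium formed in situ inserts into the C3–OTf bond, CO insertion gives the acyl complex of divalent palladium and Et3SiH delivers the hydride, all at sp2 carbon so that C1 and C2 are not affected.

Step 11
Reactants: 21 the tribenzyl enal of step 10
Product: 22 vitedoin A, (1S,2R)-7-hydroxy-1-(4-hydroxy-3-methoxyphenyl)-2-(hydroxymethyl)-8-methoxy-1,2-dihydronaphthalene-3-carbaldehyde
Conditions: BCl3, C6HMe5, CH2Cl2, −78 → −30 °C; MeOH quench, aq work-up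
Reagents that add atoms: none
Why: Lewis-acid debenzylation: BCl3 activates the three benzyl ethers and pentamethylbenzene takes up the benzyl cations by Friedel–Crafts alkylation, which at low temperature should spare the two aryl methyl ethers, the enal, the C3=C4 alkene (which rules out hydrogenolysis) and both stereocentres.

## Compound list

| No. | Name | SMILES | Role |
|---|---|---|---|
| 1 | 4-(benzyloxy)-3-methoxyphenol | COc1cc(O)ccc1OCc1ccccc1 | starting material |
| 2 | 4-(benzyloxy)-3-methoxyphenyl N-isopropylcarbamate | COc1cc(OC(=O)NC(C)C)ccc1OCc1ccccc1 | intermediate |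
| 3 | N-(tert-butyldimethylsilyl) derivative of 2 (not isolated) | COc1cc(OC(=O)N(C(C)C)[Si](C)(C)C(C)(C)C)ccc1OCc1ccccc1 | intermediate |
| 4 | C2-lithio derivative of 3 (not isolated) | COc1c([Li])c(OC(=O)N(C(C)C)[Si](C)(C)C(C)(C)C)ccc1OCc1ccccc1 | intermediate |
| 5 | 4-(benzyloxy)-3-methoxy-2-(trimethylsilyl)phenyl N-(tert-butyldimethylsilyl)-N-isopropylcarbamate (not isolated) | COc1c([Si](C)(C)C)c(OC(=O)N(C(C)C)[Si](C)(C)C(C)(C)C)ccc1OCc1ccccc1 | intermediate |
| 6 | 4-(benzyloxy)-3-methoxy-2-(trimethylsilyl)phenyl N-isopropylcarbamate | COc1c([Si](C)(C)C)c(OC(=O)NC(C)C)ccc1OCc1ccccc1 | intermediate |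
| 7 | 4-(benzyloxy)-3-methoxy-2-(trimethylsilyl)phenol, present as its DBU phenolate (not isolated) | COc1c([Si](C)(C)C)c(O)ccc1OCc1ccccc1 | intermediate |
| 8 | 4-(benzyloxy)-3-methoxy-2-(trimethylsilyl)phenyl trifluoromethanesulfonate | COc1c([Si](C)(C)C)c(OS(=O)(=O)C(F)(F)F)ccc1OCc1ccccc1 | intermediate |
| 9 | 4-(benzyloxy)-3-methoxybenzaldehyde | COc1cc(C=O)ccc1OCc1ccccc1 | starting material |
| 10 | methyl vinyl ketone | CC(=O)C=C | starting material |
| 11 | rac-3-{[4-(benzyloxy)-3-methoxyphenyl](hydroxy)methyl}but-3-en-2-one | CC(=O)C(=C)C(O)c1ccc(OCc2ccccc2)c(OC)c1 | intermediate |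
| 12 | (E)-3-[(benzyloxy)methyl]-4-[4-(benzyloxy)-3-methoxyphenyl]but-3-en-2-one | CC(=O)/C(COCc1ccccc1)=C/c1ccc(OCc2ccccc2)c(OC)c1 | intermediate |
| 13 | 2-(methoxymethyl)pyrrolidine (one enantiomer; drawn without its configuration here and in 14, 16, 17, F7 and F8) | COCC1CCCN1 | starting material |
| 14 | 1-{(3Z)-3-[(benzyloxy)methyl]-4-[4-(benzyloxy)-3-methoxyphenyl]buta-1,3-dien-2-yl}-2-(methoxymethyl)pyrrolidine | COCC1CCCN1C(=C)/C(COCc1ccccc1)=C/c1ccc(OCc2ccccc2)c(OC)c1 | intermediate |
| 15 | 4-(benzyloxy)-3-methoxybenzyne (not isolated) | COC1=C(OCc2ccccc2)C=CC#C1 | intermediate |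
| 16 | (1R) C2=C3 enamine cycloadduct, with auxiliary | COc1cc([C@H]2c3c(ccc(OCc4ccccc4)c3OC)CC(N4CCCC4COC)=C2COCc2ccccc2)ccc1OCc1ccccc1 | intermediate |
| 17 | (1S,2R) C3=C4 enamine, 1,2-trans, with auxiliary (not isolated) | COc1cc([C@H]2c3c(ccc(OCc4ccccc4)c3OC)C=C(N4CCCC4COC)[C@@H]2COCc2ccccc2)ccc1OCc1ccccc1 | intermediate |
| 18 | (1S,2S) trans 2-tetralone (C3 ketone) | COc1cc([C@H]2c3c(ccc(OCc4ccccc4)c3OC)CC(=O)[C@@H]2COCc2ccccc2)ccc1OCc1ccccc1 | intermediate |
| 19 | potassium C3=C4 enolate of 18 (not isolated) | COc1cc([C@H]2c3c(ccc(OCc4ccccc4)c3OC)C=C([O-])[C@@H]2COCc2ccccc2)ccc1OCc1ccccc1.[K+] | intermediate |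
| 20 | (1S,2S) C3 enol triflate | COc1cc([C@H]2c3c(ccc(OCc4ccccc4)c3OC)C=C(OS(=O)(=O)C(F)(F)F)[C@@H]2COCc2ccccc2)ccc1OCc1ccccc1 | intermediate |
| 21 | (1S,2R) tri-O-benzyl vitedoin A | COc1cc([C@H]2c3c(ccc(OCc4ccccc4)c3OC)C=C(C=O)[C@@H]2COCc2ccccc2)ccc1OCc1ccccc1 | intermediate |
| 22 | vitedoin A | COc1cc([C@H]2c3c(ccc(O)c3OC)C=C(C=O)[C@@H]2CO)ccc1O | target |

## Step count

- Total step count: 11.
- Longest linear sequence: 8 steps (steps 4–11 from 9; equally steps 1–3 and 7–11 from 1).

## Steps most likely to fail

**(a) Step 7.**
- What may go wrong: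
  - The early transition state of a very reactive aryne may give poor facial discrimination.
  - The enamine may be diverted into [2+2] addition or simple arylation.
  - The diene may be hydrolysed by adventitious water.
- The fallback uses known chemistry only. It sets out from 12 and 8 and comes back to the route at 18.
- Soft enolisation of 12 (TBSOTf, Et3N, CH2Cl2, 0 °C) gives the (3E)-2-(tert-butyldimethylsilyloxy) diene F1.
- Diels–Alder reaction of F1 with aryne 15 released from 8 (CsF, MeCN, rt) is the established case of a 3-alkoxyaryne with a 2-oxygenated diene. With the same regiochemistry it gives the racemic silyl enol ether cycloadduct F2.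
- HF·pyridine in THF cleaves F2 to the racemic ketone as a C2-epimer mixture F3.
- Condensation of F3 with pyrrolidine (4 Å MS, toluene) gives the racemic trans C3=C4 pyrrolidine enamine F4, in which the same A(1,3) and peri strain fix the 1,2-trans relation.
- Buffered hydrolysis as in step 8 gives the racemic trans ketone. This is 18 together with its (1R,2R) enantiomer F5, which is removed by preparative HPLC on a chiral stationary phase.
- Half of the material is given up in exchange for an absolute configuration that no longer depends on the auxiliary.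

**(b) Step 8.**
- What may go wrong:
  - Equilibration at C2 may be incomplete, because kinetic protonation anti to the aryl group favours the cis series.
  - Acid may assist loss of benzyl alcohol from the β-(alkoxymethyl) enamine.
  - Air may oxidise the dihydronaphthalene.
- The fallback sets C2 by C–C bond formation instead of protonation. It sets out from 9, 13 and 8 and comes back at 17.
- Claisen–Schmidt condensation of 9 with acetone (aq NaOH) gives (E)-4-[4-(benzyloxy)-3-methoxyphenyl]but-3-en-2-one F6.
- TiCl4/Et3N condensation of F6 with 13, used as whichever enantiomer delivers (1S)-F8, gives the C2-unsubstituted amino diene F7.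
- Cycloaddition of F7 with 15 under the conditions of step 7 gives the (1S) C2-unsubstituted C2=C3 enamine F8.
- Before any proton source is admitted, BnOCH2Cl and i-Pr2NEt are added to F8. Stork enamine alkylation then takes place at C2 from the face opposite the pseudoaxial C1 aryl group.
- Loss of the C4 proton then gives 17 directly, and 17 is hydrolysed as in the second half of step 8.

**(c) Step 6.**
- What may go wrong:
  - The amine may add in conjugate fashion and expel the allylic benzyloxy group under TiCl4 activation.
  - The alkene geometry may be scrambled.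
  - Condensation of the hindered ketone may be incomplete.
- The fallback builds the C–N bond by alkyne hydroamination. It sets out from 12 and comes back at 14.
- Kinetic deprotonation of the methyl group (LDA, THF, −78 °C) and trapping with ClP(O)(OEt)2 give the (3E)-dienyl diethyl phosphate F9.
- Elimination with further LDA gives the (Z)-enyne F10.
- Addition of 13 under Hg(OAc)2 catalysis (Et3N, THF, rt; catalytic aminomercuration of a conjugated enyne) places nitrogen on the internal alkyne carbon and gives 14.

## Further compounds

F1 | step 7 | tert-butyl({(3E)-3-[(benzyloxy)methyl]-4-[4-(benzyloxy)-3-methoxyphenyl]buta-1,3-dien-2-yl}oxy)dimethylsilane | C=C(O[Si](C)(C)C(C)(C)C)/C(COCc1ccccc1)=C/c1ccc(OCc2ccccc2)c(OC)c1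
F2 | step 7 | racemic C2=C3 tert-butyldimethylsilyl enol ether cycloadduct | COc1cc(C2c3c(ccc(OCc4ccccc4)c3OC)CC(O[Si](C)(C)C(C)(C)C)=C2COCc2ccccc2)ccc1OCc1ccccc1
F3 | step 7 | racemic C3 ketone, mixture of C2 epimers | COc1cc(C2c3c(ccc(OCc4ccccc4)c3OC)CC(=O)C2COCc2ccccc2)ccc1OCc1ccccc1
F4 | step 7 | racemic 1,2-trans C3=C4 pyrrolidine enamine (one enantiomer drawn) | COc1cc([C@H]2c3c(ccc(OCc4ccccc4)c3OC)C=C(N4CCCC4)[C@@H]2COCc2ccccc2)ccc1OCc1ccccc1
F5 | step 7 | (1R,2R) enantiomer of 18 | COc1cc([C@@H]2c3c(ccc(OCc4ccccc4)c3OC)CC(=O)[C@H]2COCc2ccccc2)ccc1OCc1ccccc1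
F6 | step 8 | (E)-4-[4-(benzyloxy)-3-methoxyphenyl]but-3-en-2-one | CC(=O)/C=C/c1ccc(OCc2ccccc2)c(OC)c1
F7 | step 8 | 1-{(3E)-4-[4-(benzyloxy)-3-methoxyphenyl]buta-1,3-dien-2-yl}-2-(methoxymethyl)pyrrolidine | COCC1CCCN1C(=C)/C=C/c1ccc(OCc2ccccc2)c(OC)c1
F8 | step 8 | (1S) C2-unsubstituted C2=C3 enamine cycloadduct, with auxiliary | COc1cc([C@H]2c3c(ccc(OCc4ccccc4)c3OC)CC(N4CCCC4COC)=C2)ccc1OCc1ccccc1
F9 | step 6 | (3E)-3-[(benzyloxy)methyl]-4-[4-(benzyloxy)-3-methoxyphenyl]buta-1,3-dien-2-yl diethyl phosphate | C=C(OP(=O)(OCC)OCC)/C(COCc1ccccc1)=C/c1ccc(OCc2ccccc2)c(OC)c1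
F10 | step 6 | (Z)-1-(benzyloxy)-4-{2-[(benzyloxy)methyl]but-1-en-3-yn-1-yl}-2-methoxybenzene | C#C/C(COCc1ccccc1)=C/c1ccc(OCc2ccccc2)c(OC)c1
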